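Ring A of the aromatic tricyclic half (C1–C5, C10) is closed last, at the C4–C5 bond, after a Diels–Alder union of a labdatriene acid with a ring-A-seco methylene lactone. The key step is a 6-exo reductive Heck cyclization: the C5 alkenyl iodide of ring B adds across the isopropenyl end of the C10 side chain; because C4 becomes quaternary, the neopentyl palladium cannot β-eliminate and formate delivers hydride, so one operation closes ring A and writes the gem-dimethyl group at C4. The precursor is the hexacyclic spiro adduct carrying a 4-methylpent-4-enyl chain on C10. The C5=C6 alkene left behind is reduced later through the 7-ketone to set the trans A/B fusion.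

Key step: step 24

Remark on numbering: terpenoid numbering is used, C1–C20 for the aryl tricyclic half and C1′–C20′ for the bicyclic half; α is the face opposite to the C10 methyl group.
Remark on stereochemistry: 3, 10 and 21 are racemic (for 10 the SMILES shows the enantiomer carried on); 9 is a 2E/2Z mixture, which is harmless because C10′ passes through a planar radical.

Step 1
Reactants: 1 methacrolein; 2 (1,3-dioxolan-2-ylmethyl)magnesium bromide
Product: 3 rac-1-(1,3-dioxolan-2-yl)-3-methylbut-3-en-2-ol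
Conditions: THF, −78 to 0 °C; H2O work-up
Reagents that add atoms: none
Why: Grignard 1,2-addition to the enal is expected at low temperature; the carbinol centre is racemic and is erased in step 2.

Step 2
Reactants: 3 rac-1-(1,3-dioxolan-2-yl)-3-methylbut-3-en-2-ol
Product: 4 ethyl (4E)-6-(1,3-dioxolan-2-yl)-4-methylhex-4-enoate
Conditions: CH3C(OEt)3 (5 equiv), EtCO2H (5 mol %), 140 °C, EtOH distilled off
Reagents that add atoms: triethyl orthoacetate, CC(OCC)(OCC)OCC
Why: Johnson–Claisen [3,3] rearrangement through a chair with the dioxolanylmethyl group equatorial should give the E trisubstituted alkene.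

Step 3
Reactants: 4 ethyl (4E)-6-(1,3-dioxolan-2-yl)-4-methylhex-4-enoate
Product: 5 (4E)-6-(1,3-dioxolan-2-yl)-4-methylhex-4-enal
Conditions: DIBAL-H (1.05 equiv), CH2Cl2, −78 °C; aq. Rochelle salt
Reagents that add atoms: none
Why: Partial ester reduction; the aluminium hemiacetal is stable at −78 °C and releases the aldehyde on work-up.

Step 4
Reactants: 6 trimethyl phosphonoacetate; 7 5-bromo-2-methylpent-1-ene
Product: 8 methyl 2-(dimethoxyphosphoryl)-6-methylhept-6-enoate
Conditions: NaH, DMF, 0 to 60 °C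
Reagents that add atoms: none
Why: SN2 mono-alkylation of the phosphonoacetate sodium salt by the primary bromide.

Step 5
Reactants: 8 methyl 2-(dimethoxyphosphoryl)-6-methylhept-6-enoate; 5 (4E)-6-(1,3-dioxolan-2-yl)-4-methylhex-4-enal
Product: 9 methyl (6E)-8-(1,3-dioxolan-2-yl)-6-methyl-2-(4-methylpent-4-enyl)octa-2,6-dienoate
Conditions: NaH, THF, 0 to 25 °C
Reagents that add atoms: none
Why: Horner–Wadsworth–Emmons olefination gives the trisubstituted enoate; its geometry need not be controlled.

Step 6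
Reactants: 9 methyl (6E)-8-(1,3-dioxolan-2-yl)-6-methyl-2-(4-methylpent-4-enyl)octa-2,6-dienoate
Product: 10 rac-methyl (1S*,4aS*,8aR*)-1-(1,3-dioxolan-2-ylmethyl)-5,5-dimethyl-2-methylidenedecahydronaphthalene-8a-carboxylate
Conditions: [Co(tBu4-salen)Cl] (chloro[N,N′-ethylenebis(3,5-di-tert-butylsalicylideneiminato)]cobalt, trivalent cobalt; 5 mol %), PhSiH3 (8 mol %), degassed benzene, 22 °C, stopped at full conversion of 9
Reagents that add atoms: none
Why: Hydrogen-atom-transfer radical cycloisomerization: cobalt hydride adds H to the isopropenyl group, the tertiary C4′ radical closes 6-endo on the enoate β-carbon, the α-ester C10′ radical closes 6-endo on the E alkene through a chair–chair transition state (trans fusion, C9′ chain equatorial), and divalent cobalt takes a methyl hydrogen from the C8′ radical to leave the exocyclic alkene.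

Step 7
Reactants: 10 rac-methyl (1S*,4aS*,8aR*)-1-(1,3-dioxolan-2-ylmethyl)-5,5-dimethyl-2-methylidenedecahydronaphthalene-8a-carboxylate
Product: 11 methyl (1S,4aS,8aR)-1-(1,3-dioxolan-2-ylmethyl)-5,5-dimethyl-2-methylidenedecahydronaphthalene-8a-carboxylate
Conditions: preparative SFC, amylose tris(3,5-dimethylphenylcarbamate) phase, CO2/MeOH
Reagents that add atoms: none
Why: Chromatographic resolution on a chiral stationary phase fixes the absolute configuration of C5′, C9′ and C10′; the enantiomer is to be assigned by X-ray analysis of a derivative.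

Step 8
Reactants: 11 methyl (1S,4aS,8aR)-1-(1,3-dioxolan-2-ylmethyl)-5,5-dimethyl-2-methylidenedecahydronaphthalene-8a-carboxylate
Product: 12 methyl (1S,4aS,8aR)-5,5-dimethyl-2-methylidene-1-(2-oxoethyl)decahydronaphthalene-8a-carboxylate
Conditions: 2 M aq. HCl, THF, 25 °C
Reagents that add atoms: water, O
Why: Acetal hydrolysis; dilute acid at room temperature should leave the exocyclic alkene in place.

Step 9
Reactants: 12 methyl (1S,4aS,8aR)-5,5-dimethyl-2-methylidene-1-(2-oxoethyl)decahydronaphthalene-8a-carboxylate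
Product: 13 methyl (1S,4aS,8aR)-5,5-dimethyl-2-methylidene-1-[(2E)-3-methyl-4-oxobut-2-enyl]decahydronaphthalene-8a-carboxylate
Conditions: Ph3P=C(CH3)CHO, toluene, 90 °C
Reagents that add atoms: 2-(triphenylphosphoranylidene)propanal, CC(C=O)=P(c1ccccc1)(c1ccccc1)c1ccccc1
Why: Wittig reaction of a stabilized ylide, expected to give the E trisubstituted enal.

Step 10
Reactants: 13 methyl (1S,4aS,8aR)-5,5-dimethyl-2-methylidene-1-[(2E)-3-methyl-4-oxobut-2-enyl]decahydronaphthalene-8a-carboxylate
Product: 14 methyl (5S,9S,10R)-labda-8(17),12E,14-trien-20-oate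
Conditions: Ph3PCH3Br, KHMDS, THF, 0 °C
Reagents that add atoms: methyltriphenylphosphonium bromide, C[P+](c1ccccc1)(c1ccccc1)c1ccccc1.[Br-]
Why: Wittig methylenation of the enal gives the E diene; the hindered angular ester should not react.

Step 11
Reactants: 14 methyl (5S,9S,10R)-labda-8(17),12E,14-trien-20-oate
Product: 15 (5S,9S,10R)-labda-8(17),12E,14-trien-20-oic acid
Conditions: NaSEt (5 equiv), DMF, 90 °C; then 1 M HCl
Reagents that add atoms: none
Why: SN2 O-demethylation by thiolate cleaves the hindered axial methyl ester without attack at the acyl carbon.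

Step 12
Reactants: 16 6-methoxy-1-tetralone
Product: 17 5-bromo-6-methoxy-1-tetralone
Conditions: NBS, MeCN, 25 °C
Reagents that add atoms: N-bromosuccinimide, O=C1CCC(=O)N1Br
Why: Electrophilic aromatic bromination ortho to the methoxy group at the position next to the ring junction.

Step 13
Reactants: 17 5-bromo-6-methoxy-1-tetralone
Product: 19 8-bromo-7-methoxy-4-methyl-1,2-dihydronaphthalene, via tertiary alcohol 18 (not isolated)
Conditions: MeMgBr, THF, 0 °C; then p-TsOH (cat.), toluene, 80 °C
Reagents that add atoms: methylmagnesium bromide, C[Mg]Br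
Why: Grignard addition followed by acid-catalysed dehydration of the tertiary benzylic alcohol to the styrene-type alkene.

Step 14
Reactants: 19 8-bromo-7-methoxy-4-methyl-1,2-dihydronaphthalene
Product: 21 rac-5-bromo-6-methoxy-1-methyl-3,4-dihydronaphthalen-2(1H)-one, via epoxide 20 (not isolated)
Conditions: mCPBA, NaHCO3, CH2Cl2, 0 °C; then BF3·OEt2 (5 mol %), 0 °C
Reagents that add atoms: mCPBA, O=C(OO)c1cccc(Cl)c1
Why: Epoxidation then Meinwald rearrangement: opening to the benzylic cation para to the methoxy group and 1,2-hydride shift give the 2-tetralone.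

Step 15
Reactants: 21 rac-5-bromo-6-methoxy-1-methyl-3,4-dihydronaphthalen-2(1H)-one; 7 5-bromo-2-methylpent-1-ene
Product: 22 (1R)-5-bromo-6-methoxy-1-methyl-1-(4-methylpent-4-enyl)-3,4-dihydronaphthalen-2(1H)-one
Conditions: N-[4-(trifluoromethyl)benzyl]cinchonidinium bromide (10 mol %), 50 % aq. NaOH, toluene, 0 to 15 °C
Reagents that add atoms: none
Why: Asymmetric phase-transfer alkylation of the benzylic enolate; the chiral ammonium ion pair screens one face and creates the C10 quaternary centre (sense assigned by analogy with 1-methyl-2-tetralone alkylations; the pseudoenantiomeric cinchoninium salt gives the antipode).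

Step 16
Reactants: 22 (1R)-5-bromo-6-methoxy-1-methyl-1-(4-methylpent-4-enyl)-3,4-dihydronaphthalen-2(1H)-one
Product: 23 tert-butyl 2-[(5R)-2-methoxy-5-methyl-5-(4-methylpent-4-enyl)-6-oxo-5,6,7,8-tetrahydronaphthalen-1-yl]acetate
Conditions: BrZnCH2CO2tBu (2 equiv), Pd2(dba)3 (2.5 mol %), Q-Phos (5 mol %), THF, 65 °C
Reagents that add atoms: 2-tert-butoxy-2-oxoethylzinc bromide, CC(C)(C)OC(=O)C[Zn]Br
Why: Negishi-type α-arylation of a zinc ester enolate, which is neutral enough to tolerate the ketone.

Step 17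
Reactants: 23 tert-butyl 2-[(5R)-2-methoxy-5-methyl-5-(4-methylpent-4-enyl)-6-oxo-5,6,7,8-tetrahydronaphthalen-1-yl]acetate
Product: 25 tert-butyl 2-[(5R)-6-iodo-2-methoxy-5-methyl-5-(4-methylpent-4-enyl)-5,8-dihydronaphthalen-1-yl]acetate, via hydrazone 24 (not isolated)
Conditions: N2H4·H2O, Et3N, EtOH, 80 °C; then I2, tetramethylguanidine, THF, 0 to 25 °C
Reagents that add atoms: iodine, II; hydrazine hydrate, NN.O (its nitrogen stays only in 24)
Why: Barton vinyl iodide synthesis under non-enolizing conditions that spare the acidic arylacetate; only C6 carries hydrogen, so the C5=C6 iodoalkene is the single regioisomer.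

Step 18
Reactants: 25 tert-butyl 2-[(5R)-6-iodo-2-methoxy-5-methyl-5-(4-methylpent-4-enyl)-5,8-dihydronaphthalen-1-yl]acetate
Product: 26 tert-butyl 2-[(5R)-6-iodo-2-methoxy-5-methyl-5-(4-methylpent-4-enyl)-8-oxo-5,8-dihydronaphthalen-1-yl]acetate
Conditions: Rh2(cap)4 (cap = caprolactamate; 1 mol %), aq. t-BuOOH (5 equiv), K2CO3, CH2Cl2, 25 °C
Reagents that add atoms: tert-butyl hydroperoxide, CC(C)(C)OO
Why: Peroxyl-radical allylic oxidation at C7, the only CH2 that is both benzylic and allylic and hence the weakest C–H bond.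

Step 19
Reactants: 26 tert-butyl 2-[(5R)-6-iodo-2-methoxy-5-methyl-5-(4-methylpent-4-enyl)-8-oxo-5,8-dihydronaphthalen-1-yl]acetate
Product: 28 (6R)-7-iodo-6-methyl-6-(4-methylpent-4-enyl)naphtho[2,1-b]furan-2,9(1H,6H)-dione, via hydroxy acid 27 (not isolated)
Conditions: BCl3 (3 equiv), n-Bu4NI (3 equiv), CH2Cl2, −78 to 0 °C; H2O; then p-TsOH (cat.), toluene, 50 °C
Reagents that add atoms: none
Why: Lewis acid/iodide cleavage of the aryl methyl ether and the tert-butyl ester without protic acid that would add to the isopropenyl group, then acid-catalysed lactonization to the benzofuranone.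

Step 20
Reactants: 28 (6R)-7-iodo-6-methyl-6-(4-methylpent-4-enyl)naphtho[2,1-b]furan-2,9(1H,6H)-dione
Product: 29 (6R,9R)-9-hydroxy-7-iodo-6-methyl-6-(4-methylpent-4-enyl)-6,9-dihydronaphtho[2,1-b]furan-2(1H)-one
Conditions: (S)-2-methyl-CBS-oxazaborolidine (20 mol %), catecholborane, toluene, −78 to −40 °C
Reagents that add atoms: none
Why: Corey–Bakshi–Shibata 1,2-reduction with the aryl group as the large substituent; catalyst control should give the 7α (R) carbinol, cis to the C10 side chain.

Step 21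
Reactants: 29 (6R,9R)-9-hydroxy-7-iodo-6-methyl-6-(4-methylpent-4-enyl)-6,9-dihydronaphtho[2,1-b]furan-2(1H)-one
Product: 30 tert-butyldimethylsilyl ether of 29
Conditions: TBSOTf, 2,6-lutidine, CH2Cl2, −78 °C
Reagents that add atoms: tert-butyldimethylsilyl triflate, CC(C)(C)[Si](C)(C)OS(=O)(=O)C(F)(F)F
Why: Silylation of the hindered alcohol; the ether blocks oxa-Michael addition to the later methylene lactone and serves as the facial control element in step 23.

Step 22
Reactants: 30 tert-butyldimethylsilyl ether of 29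
Product: 31 (6R,9R)-9-(tert-butyldimethylsilyloxy)-7-iodo-6-methyl-1-methylidene-6-(4-methylpent-4-enyl)-6,9-dihydronaphtho[2,1-b]furan-2(1H)-one
Conditions: paraformaldehyde, i-Pr2NH2+ CF3CO2−, THF, 65 °C
Reagents that add atoms: formaldehyde (as paraformaldehyde), C=O
Why: Mannich-type α-methylenation (aminomethylation then elimination) of the acidic benzofuranone CH2.

Step 23
Reactants: 15 (5S,9S,10R)-labda-8(17),12E,14-trien-20-oic acid; 31 (6R,9R)-9-(tert-butyldimethylsilyloxy)-7-iodo-6-methyl-1-methylidene-6-(4-methylpent-4-enyl)-6,9-dihydronaphtho[2,1-b]furan-2(1H)-one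
Product: 32 Diels–Alder adduct (spiro-cyclohexene lactone with 7α-silyloxy, C5 iodide and the C10 4-methylpent-4-enyl chain)
Conditions: 15 (1.5 equiv), toluene (2 M), BHT (cat.), 40 °C, dark
Reagents that add atoms: none
Why: Thermal Diels–Alder reaction; C12′ bonds to the quaternary α-carbon ("ortho" orientation), the lactone carbonyl is exo and the arene endo as expected for an s-cis-locked α-methylene lactone, and the diene attacks the β face, anti to the pseudo-axial 7α-silyloxy group, which sets the spiro carbon and C12′.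

Step 24
Reactants: 32 Diels–Alder adduct
Product: 33 ring-A-closed 5-ene (4,4-dimethyl, 7α-silyloxy)
Conditions: Pd(OAc)2 (10 mol %), PPh3 (25 mol %), HCO2Na (3 equiv), Et4NCl, DMF, 80 °C
Reagents that add atoms: none
Why: Zerovalent palladium inserts into the C5–I bond, the alkenylpalladium adds syn across the isopropenyl group to form C4–C5, and the resulting neopentyl palladium, which has no β-hydrogen because C4 is quaternary, exchanges iodide for formate, loses CO2 and reductively eliminates the second C4 methyl group. The closest known reaction type is the hydride-terminated (reductive) intramolecular Heck cyclization. Ring A closes in the 6-exo-trig mode. No stereocentre is created (C4 carries two methyl groups, C5 stays sp2); the C10 centre set in step 15 is untouched and the C5 configuration is set in step 26. The step needs exo over 7-endo insertion, which the smaller ring and the usual preference of carbopalladation secure, and chemoselectivity over the three other alkenes, which only the tethered isopropenyl group can meet intramolecularly. Excess formate is meant to intercept the neopentyl palladium before it can add back to C5=C6.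

Step 25
Reactants: 33 ring-A-closed 5-ene (4,4-dimethyl, 7α-silyloxy)
Product: 35 5-en-7-one, via 7α-alcohol 34 (not isolated)
Conditions: TBAF, AcOH, THF, 25 °C; filtration through silica; then MnO2 (20 equiv), CH2Cl2, 25 °C
Reagents that add atoms: none
Why: Buffered fluoride desilylation, then MnO2 oxidation, which is selective for the allylic and benzylic C7 alcohol.

Step 26
Reactants: 35 5-en-7-one
Product: 36 7-ketone with 5α-H (trans A/B)
Conditions: SmI2 (2.5 equiv), t-BuOH (2 equiv), HMPA, THF, −78 °C; aq. NH4Cl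
Reagents that add atoms: none
Why: Electron-transfer conjugate reduction of the aryl enone, which is insensitive to the crowding at C5; the C5 carbanion should be protonated from the α face, anti to the axial C10 and C4β methyl groups, giving the more stable trans fusion, while the samarium enolate protects the ketone until work-up.

Step 27
Reactants: 36 7-ketone with 5α-H (trans A/B)
Product: 37 7β-alcohol
Conditions: NaBH4, MeOH/THF, −20 °C
Reagents that add atoms: none
Why: Hydride 1,2-reduction by axial attack from the α face, the β face being screened by C12′ of the spiro ring, should give the pseudo-equatorial 7β-alcohol.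

Step 28
Reactants: 37 7β-alcohol
Product: 39 7β-acetate 13′(16′)-en-14′-one, via hydroperoxide 38 (not isolated)
Conditions: O2, tetraphenylporphyrin (cat.), white LED, CH2Cl2, 0 °C; then Ac2O, pyridine, DMAP, 0 to 25 °C; aq. NaHCO3
Reagents that add atoms: dioxygen, O=O; acetic anhydride, CC(=O)OC(C)=O
Why: Schenck ene reaction of singlet oxygen at the only trisubstituted alkene (hydrogen from the C16′ methyl, oxygen to C14′), then Kornblum–DeLaMare dehydration of the allylic hydroperoxide by Ac2O/pyridine, which also acetylates the 7β-hydroxyl; the C14′ configuration of 38 is lost in the ketone.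

Step 29
Reactants: 39 7β-acetate 13′(16′)-en-14′-one
Product: 40 target CNP0558742.1
Conditions: NaBH4, CeCl3·7H2O, MeOH/THF, −78 °C
Reagents that add atoms: none
Why: Luche 1,2-reduction of the exo-methylene enone; the C12′ substituent, held pseudo-axial by A(1,3) strain with the exocyclic methylene, blocks its own face, so hydride should arrive from the opposite face and leave the 14′-hydroxyl cis to C11′.

Compound list
1 | methacrolein | C=C(C)C=O | starting material
2 | (1,3-dioxolan-2-ylmethyl)magnesium bromide | Br[Mg]CC1OCCO1 | starting material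
3 | rac-1-(1,3-dioxolan-2-yl)-3-methylbut-3-en-2-ol | C=C(C)C(O)CC1OCCO1 | intermediate
4 | ethyl (4E)-6-(1,3-dioxolan-2-yl)-4-methylhex-4-enoate | CCOC(=O)CC/C(C)=C/CC1OCCO1 | intermediate
5 | (4E)-6-(1,3-dioxolan-2-yl)-4-methylhex-4-enal | O=CCC/C(C)=C/CC1OCCO1 | intermediate
6 | trimethyl phosphonoacetate | COC(=O)CP(=O)(OC)OC | starting material
7 | 5-bromo-2-methylpent-1-ene | C=C(C)CCCBr | starting material
8 | methyl 2-(dimethoxyphosphoryl)-6-methylhept-6-enoate | COC(=O)C(CCCC(C)=C)P(=O)(OC)OC | intermediate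
9 | methyl (6E)-8-(1,3-dioxolan-2-yl)-6-methyl-2-(4-methylpent-4-enyl)octa-2,6-dienoate (2E/2Z mixture) | COC(=O)C(CCCC(C)=C)=CCC/C(C)=C/CC1OCCO1 | intermediate
10 | rac-methyl (1S*,4aS*,8aR*)-1-(1,3-dioxolan-2-ylmethyl)-5,5-dimethyl-2-methylidenedecahydronaphthalene-8a-carboxylate (trans-fused, 1-substituent cis to the ester) | C=C1CC[C@H]2C(C)(C)CCC[C@]2(C(=O)OC)[C@H]1CC1OCCO1 | intermediate
11 | methyl (1S,4aS,8aR)-1-(1,3-dioxolan-2-ylmethyl)-5,5-dimethyl-2-methylidenedecahydronaphthalene-8a-carboxylate (single enantiomer) | C=C1CC[C@H]2C(C)(C)CCC[C@]2(C(=O)OC)[C@H]1CC1OCCO1 | intermediate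
12 | methyl (1S,4aS,8aR)-5,5-dimethyl-2-methylidene-1-(2-oxoethyl)decahydronaphthalene-8a-carboxylate | C=C1CC[C@H]2C(C)(C)CCC[C@]2(C(=O)OC)[C@H]1CC=O | intermediate
13 | methyl (1S,4aS,8aR)-5,5-dimethyl-2-methylidene-1-[(2E)-3-methyl-4-oxobut-2-enyl]decahydronaphthalene-8a-carboxylate | C=C1CC[C@H]2C(C)(C)CCC[C@]2(C(=O)OC)[C@H]1C/C=C(\C)C=O | intermediate
14 | methyl (5S,9S,10R)-labda-8(17),12E,14-trien-20-oate | C=C1CC[C@H]2C(C)(C)CCC[C@]2(C(=O)OC)[C@H]1C/C=C(\C)C=C | intermediate
15 | (5S,9S,10R)-labda-8(17),12E,14-trien-20-oic acid | C=C1CC[C@H]2C(C)(C)CCC[C@]2(C(=O)O)[C@H]1C/C=C(\C)C=C | intermediate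
16 | 6-methoxy-1-tetralone | COc1ccc2c(c1)CCCC2=O | starting material
17 | 5-bromo-6-methoxy-1-tetralone | COc1ccc2c(c1Br)CCCC2=O | intermediate
18 | 5-bromo-6-methoxy-1-methyl-1,2,3,4-tetrahydronaphthalen-1-ol | COc1ccc2c(c1Br)CCCC2(C)O | intermediate
19 | 8-bromo-7-methoxy-4-methyl-1,2-dihydronaphthalene | COc1ccc2c(c1Br)CCC=C2C | intermediate
20 | 3,4-epoxide of 19 | COc1ccc2c(c1Br)CCC1OC21C | intermediate
21 | rac-5-bromo-6-methoxy-1-methyl-3,4-dihydronaphthalen-2(1H)-one | COc1ccc2c(c1Br)CCC(=O)C2C | intermediate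
22 | (1R)-5-bromo-6-methoxy-1-methyl-1-(4-methylpent-4-enyl)-3,4-dihydronaphthalen-2(1H)-one | COc1ccc2c(c1Br)CCC(=O)[C@]2(C)CCCC(C)=C | intermediate
23 | tert-butyl 2-[(5R)-2-methoxy-5-methyl-5-(4-methylpent-4-enyl)-6-oxo-5,6,7,8-tetrahydronaphthalen-1-yl]acetate | COc1ccc2c(c1CC(=O)OC(C)(C)C)CCC(=O)[C@]2(C)CCCC(C)=C | intermediate
24 | hydrazone of 23 | COc1ccc2c(c1CC(=O)OC(C)(C)C)CCC(=NN)[C@]2(C)CCCC(C)=C | intermediate
25 | tert-butyl 2-[(5R)-6-iodo-2-methoxy-5-methyl-5-(4-methylpent-4-enyl)-5,8-dihydronaphthalen-1-yl]acetate | COc1ccc2c(c1CC(=O)OC(C)(C)C)CC=C(I)[C@]2(C)CCCC(C)=C | intermediate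
26 | tert-butyl 2-[(5R)-6-iodo-2-methoxy-5-methyl-5-(4-methylpent-4-enyl)-8-oxo-5,8-dihydronaphthalen-1-yl]acetate | COc1ccc2c(c1CC(=O)OC(C)(C)C)C(=O)C=C(I)[C@]2(C)CCCC(C)=C | intermediate
27 | 2-[(5R)-2-hydroxy-6-iodo-5-methyl-5-(4-methylpent-4-enyl)-8-oxo-5,8-dihydronaphthalen-1-yl]acetic acid | O=C(O)Cc1c(O)ccc2c1C(=O)C=C(I)[C@]2(C)CCCC(C)=C | intermediate
28 | (6R)-7-iodo-6-methyl-6-(4-methylpent-4-enyl)naphtho[2,1-b]furan-2,9(1H,6H)-dione | O=C1Cc2c(O1)ccc1c2C(=O)C=C(I)[C@]1(C)CCCC(C)=C | intermediate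
29 | (6R,9R)-9-hydroxy-7-iodo-6-methyl-6-(4-methylpent-4-enyl)-6,9-dihydronaphtho[2,1-b]furan-2(1H)-one (hydroxyl cis to the side chain) | O=C1Cc2c(O1)ccc1c2[C@H](O)C=C(I)[C@]1(C)CCCC(C)=C | intermediate
30 | tert-butyldimethylsilyl ether of 29 | O=C1Cc2c(O1)ccc1c2[C@H](O[Si](C)(C)C(C)(C)C)C=C(I)[C@]1(C)CCCC(C)=C | intermediate
31 | (6R,9R)-9-(tert-butyldimethylsilyloxy)-7-iodo-6-methyl-1-methylidene-6-(4-methylpent-4-enyl)-6,9-dihydronaphtho[2,1-b]furan-2(1H)-one | C=C1C(=O)Oc2ccc3c(c21)[C@H](O[Si](C)(C)C(C)(C)C)C=C(I)[C@]3(C)CCCC(C)=C | intermediate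
32 | Diels–Alder adduct: 20′-acid, 13′(14′)-ene spiro lactone, 7α-silyloxy, 5-iodo-5-ene, C10 β-methyl and α-(4-methylpent-4-enyl) | C=C1CC[C@H]2C(C)(C)CCC[C@]2(C(=O)O)[C@H]1C[C@H]1C(C)=CCC[C@]12C(=O)Oc1ccc3c(c12)[C@H](O[Si](C)(C)C(C)(C)C)C=C(I)[C@]3(C)CCCC(C)=C | intermediate
33 | ring-A-closed 5-ene, 4,4-dimethyl, 7α-silyloxy | C=C1CC[C@H]2C(C)(C)CCC[C@]2(C(=O)O)[C@H]1C[C@H]1C(C)=CCC[C@]12C(=O)Oc1ccc3c(c12)[C@H](O[Si](C)(C)C(C)(C)C)C=C1C(C)(C)CCC[C@]31C | intermediate
34 | 5-en-7α-ol | C=C1CC[C@H]2C(C)(C)CCC[C@]2(C(=O)O)[C@H]1C[C@H]1C(C)=CCC[C@]12C(=O)Oc1ccc3c(c12)[C@H](O)C=C1C(C)(C)CCC[C@]31C | intermediate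
35 | 5-en-7-one | C=C1CC[C@H]2C(C)(C)CCC[C@]2(C(=O)O)[C@H]1C[C@H]1C(C)=CCC[C@]12C(=O)Oc1ccc3c(c12)C(=O)C=C1C(C)(C)CCC[C@]31C | intermediate
36 | 7-ketone, 5α-H, trans A/B | C=C1CC[C@H]2C(C)(C)CCC[C@]2(C(=O)O)[C@H]1C[C@H]1C(C)=CCC[C@]12C(=O)Oc1ccc3c(c12)C(=O)C[C@H]1C(C)(C)CCC[C@]31C | intermediate
37 | 7β-alcohol | C=C1CC[C@H]2C(C)(C)CCC[C@]2(C(=O)O)[C@H]1C[C@H]1C(C)=CCC[C@]12C(=O)Oc1ccc3c(c12)[C@@H](O)C[C@H]1C(C)(C)CCC[C@]31C | intermediate
38 | 14′-hydroperoxide of the 13′(16′)-ene, 7β-alcohol (expected 14′ epimer drawn) | C=C1CC[C@H]2C(C)(C)CCC[C@]2(C(=O)O)[C@H]1C[C@H]1C(=C)[C@H](OO)CC[C@]12C(=O)Oc1ccc3c(c12)[C@@H](O)C[C@H]1C(C)(C)CCC[C@]31C | intermediate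
39 | 7β-acetate 13′(16′)-en-14′-one | C=C1CC[C@H]2C(C)(C)CCC[C@]2(C(=O)O)[C@H]1C[C@H]1C(=C)C(=O)CC[C@]12C(=O)Oc1ccc3c(c12)[C@@H](OC(C)=O)C[C@H]1C(C)(C)CCC[C@]31C | intermediate
40 | CNP0558742.1 | C=C1CC[C@H]2C(C)(C)CCC[C@]2(C(=O)O)[C@H]1C[C@H]1C(=C)[C@@H](O)CC[C@]12C(=O)Oc1ccc3c(c12)[C@@H](OC(C)=O)C[C@H]1C(C)(C)CCC[C@]31C | target

Total step count: 29
Longest linear sequence: 18 steps (16 to 40, steps 12–29)

Steps most likely to fail

Step 6. The cobalt hydride may re-enter the exocyclic alkene of the product and move it into the ring, and the α-ester radical may be dehydrogenated before the second ring closes. The fallback sets out from 9 and closes the rings one at a time, with no metal hydride present in the second closure. Fe(acac)3/PhSiH3 in EtOH closes ring A′ by hydrogen-atom-transfer Giese addition to give methyl 2-[(3E)-6-(1,3-dioxolan-2-yl)-4-methylhex-3-enyl]-3,3-dimethylcyclohexane-1-carboxylate F1. LDA then PhSeBr gives its 1-phenylselanyl derivative F2. Hexabutylditin under irradiation effects a phenylselanyl group-transfer 6-endo cyclization to the tertiary 8′-selenide F3. H2O2/pyridine then triggers selenoxide syn-elimination toward the methyl group, and the route is rejoined at 10.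

Step 24. The alkenylpalladium may be reduced by formate before it inserts, the neopentyl palladium may add back to C5=C6 and be lost by β-elimination, and palladium hydride may isomerize the exocyclic alkenes. The fallback goes from 32 directly to 33 by a radical chain instead of palladium catalysis: (Me3Si)3SiH and AIBN in benzene at 80 °C generate the C5 alkenyl radical, which closes 6-exo onto C4, and the neopentyl radical takes hydrogen from the silane. No new compound is involved.

Step 26. SmI2 may over-reduce the aryl ketone or attack the aryl lactone, and C5 may be protonated from the β face. The fallback goes from 35 to 36 by hydride conjugate reduction with [(Ph3P)CuH]6 in wet benzene, in which hydride is delivered to C5 from the less hindered α face and the copper enolate is protonated on work-up. No new compound is involved.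

Further compounds
F1 | step 6 | methyl 2-[(3E)-6-(1,3-dioxolan-2-yl)-4-methylhex-3-enyl]-3,3-dimethylcyclohexane-1-carboxylate | COC(=O)C1CCCC(C)(C)C1CC/C(C)=C/CC1OCCO1
F2 | step 6 | methyl 2-[(3E)-6-(1,3-dioxolan-2-yl)-4-methylhex-3-enyl]-3,3-dimethyl-1-(phenylselanyl)cyclohexane-1-carboxylate | COC(=O)C1([Se]c2ccccc2)CCCC(C)(C)C1CC/C(C)=C/CC1OCCO1
F3 | step 6 | methyl 1-(1,3-dioxolan-2-ylmethyl)-2,5,5-trimethyl-2-(phenylselanyl)decahydronaphthalene-8a-carboxylate | CC1([Se]c2ccccc2)CC[C@H]2C(C)(C)CCC[C@]2(C(=O)OC)[C@H]1CC1OCCO1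
F0 | step 24 | none | none
F0 | step 26 | none | none
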